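**Retrosynthetic overview** (prostanoid numbering: ester C1, chain acetate C4, C5=C6, ketone C9, C10=C11, tertiary acetate C12, butyl C17–C20)

1. Feature: the cyclobutane C7–C8–C15–C16 is spiro at C8 to the cyclopentenone C8–C9–C10–C11–C12 and fused along C8–C15 to the cyclopentane C8–C12–C13–C14–C15. It is the formal [2+2] adduct of a C7=C8 alkylidene and a C15=C16 alkene joined through C12–C13–C14.
2. Last disconnection: C8–C15 and C7–C16 are cut together, giving the cross-conjugated trienone diacetate 25/26. Forward, one irradiation closes the cyclopentane and then the cyclobutane.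
3. C7=C8 is cut by aldol condensation into ring ketone 9 (C8–C20) and enal 19 (C1–C7, 4R from D-glutamic acid).
4. C12–C13 is cut by 1,2-addition of octenyl Grignard 5 to (S)-4-silyloxycyclopentenone 4; the stereocentre of 4 is relayed to C12 and then oxidised away.
5. Ring order: cyclopentenone (purchased), then cyclopentane and cyclobutane together in step 17.

Key step: step 17

Remark: enone 4 is taken as a purchasable enantiopure building block, and the aldol dehydration is assumed to give mainly the 7E alkylidene, which the light of step 17 converts into the 7Z isomer in the flask.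

**Route**

Step 1
Reactants: 1 oct-3-yn-1-ol
Product: 2 (E)-oct-3-en-1-ol
Conditions: Na, liq. NH3/THF, −33 °C; NH4Cl
Reagents that add atoms: none
Why: Dissolving-metal reduction of the internal alkyne passes through the trans vinyl radical anion and should give the E-alkene, the sodium alkoxide of the hydroxyl being inert.

Step 2
Reactants: 2 (E)-oct-3-en-1-ol
Product: 3 (E)-1-bromooct-3-ene
Conditions: CBr4, PPh3, CH2Cl2, 0 °C
Reagents that add atoms: carbon tetrabromide, BrC(Br)(Br)Br
Why: Appel bromination displaces the primary oxyphosphonium by SN2 and leaves the remote E-alkene untouched.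

Step 3
Reactants: 3 (E)-1-bromooct-3-ene; 4 (S)-4-(tert-butyldimethylsilyloxy)cyclopent-2-en-1-one
Product: 6 (1R,4S)-4-(tert-butyldimethylsilyloxy)-1-[(E)-oct-3-en-1-yl]cyclopent-2-en-1-ol (OH cis to OTBS), via (E)-oct-3-enylmagnesium bromide 5 (not isolated)
Conditions: Mg, THF, 40 °C; then 4, LaCl3·2LiCl, THF, −78 → −30 °C; NH4Cl
Reagents that add atoms: none
Why: Grignard formation and lanthanide-promoted 1,2-addition to the enone carbonyl, with attack anti to the bulky 4-silyloxy group, should set the tertiary carbinol (future C12) with OH cis to OTBS, the minor diastereomer being removed by chromatography here or at diol 7.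

Step 4
Reactants: 6 (1R,4S)-4-(tert-butyldimethylsilyloxy)-1-[(E)-oct-3-en-1-yl]cyclopent-2-en-1-ol
Product: 7 (1R,4S)-1-[(E)-oct-3-en-1-yl]cyclopent-2-ene-1,4-diol (cis-diol)
Conditions: TBAF, THF, 0 °C → rt
Reagents that add atoms: none
Why: Fluoride desilylation cleaves the secondary TBS ether under near-neutral conditions that spare the tertiary allylic alcohol and the chain alkene.

Step 5
Reactants: 7 (1R,4S)-1-[(E)-oct-3-en-1-yl]cyclopent-2-ene-1,4-diol
Product: 8 (R)-4-hydroxy-4-[(E)-oct-3-en-1-yl]cyclopent-2-en-1-one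
Conditions: MnO2, CH2Cl2, rt
Reagents that add atoms: none
Why: Manganese dioxide allylic oxidation takes only the secondary allylic alcohol, so the tertiary carbinol survives and now carries alone the configuration relayed from 4.

Step 6
Reactants: 8 (R)-4-hydroxy-4-[(E)-oct-3-en-1-yl]cyclopent-2-en-1-one
Product: 9 (R)-4-[(E)-oct-3-en-1-yl]-4-(trimethylsilyloxy)cyclopent-2-en-1-one
Conditions: TMSCl, imidazole, DMF, 0 °C → rt
Reagents that add atoms: chlorotrimethylsilane, C[Si](C)(C)Cl
Why: Silylation of the tertiary alcohol removes the acidic proton and the alkoxide-driven retro-aldol pathway before enolate chemistry.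

Step 7
Reactants: 10 D-glutamic acid
Product: 11 (R)-5-oxotetrahydrofuran-2-carboxylic acid
Conditions: NaNO2, aq. HCl, 0 °C → rt
Reagents that add atoms: none
Why: Diazotisation with double inversion through the α-lactone lets the γ-carboxylate replace the amino group with overall retention, giving the R lactone acid.

Step 8
Reactants: 11 (R)-5-oxotetrahydrofuran-2-carboxylic acid
Product: 12 (R)-5-(hydroxymethyl)dihydrofuran-2(3H)-one
Conditions: BH3·SMe2, THF, 0 °C → rt; MeOH
Reagents that add atoms: none
Why: Borane reduces the free carboxylic acid through its acyloxyborane much faster than the lactone, and the stereocentre is not involved.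

Step 9
Reactants: 12 (R)-5-(hydroxymethyl)dihydrofuran-2(3H)-one
Product: 14 (E)-3-[(R)-5-oxotetrahydrofuran-2-yl]prop-2-enal, via lactone aldehyde 13 (not isolated)
Conditions: (COCl)2, DMSO, CH2Cl2, −78 °C; Et3N; then Ph3P=CHCHO, −78 °C → rt
Reagents that add atoms: (triphenylphosphoranylidene)acetaldehyde, O=CC=P(c1ccccc1)(c1ccccc1)c1ccccc1
Why: Swern oxidation gives the configurationally labile α-acyloxy aldehyde, which is trapped in the same flask by Wittig olefination with the stabilised ylide to give the E-enal without contact with silica or strong base.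

Step 10
Reactants: 14 (E)-3-[(R)-5-oxotetrahydrofuran-2-yl]prop-2-enal
Product: 15 (R)-5-[(E)-3,3-dimethoxyprop-1-en-1-yl]dihydrofuran-2(3H)-one
Conditions: HC(OMe)3, MeOH, PPTS (cat.), rt
Reagents that add atoms: trimethyl orthoformate, COC(OC)OC
Why: Acid-catalysed acetalisation masks the enal as its dimethyl acetal so that the lactone can be opened with hydroxide in the next step.

Step 11
Reactants: 15 (R)-5-[(E)-3,3-dimethoxyprop-1-en-1-yl]dihydrofuran-2(3H)-one
Product: 18 methyl (R,E)-4-acetoxy-7,7-dimethoxyhept-5-enoate, via potassium hydroxy-carboxylate 16 (not isolated), via hydroxy methyl ester 17 (not isolated)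
Conditions: KOH (1.0 equiv), MeOH/H2O, 0 °C, evaporation; MeI, DMF, rt; then Ac2O, pyridine, DMAP, 0 °C
Reagents that add atoms: potassium hydroxide, [K+].[OH-]; iodomethane, CI; acetic anhydride, CC(=O)OC(C)=O
Why: Saponification of the γ-lactone, SN2 O-methylation of the dry carboxylate and immediate DMAP-catalysed acetylation of the freed C4 hydroxyl should trap the open chain before it relactonises, with no bond to the C4 stereocentre broken.

Step 12
Reactants: 18 methyl (R,E)-4-acetoxy-7,7-dimethoxyhept-5-enoate
Product: 19 methyl (R,E)-4-acetoxy-7-oxohept-5-enoate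
Conditions: 1 M HCl, THF, 0 °C
Reagents that add atoms: water, O
Why: Mild acid hydrolysis of the dimethyl acetal releases the E-enal at a pH at which the allylic acetate and the methyl ester are stable.

Step 13
Reactants: 9 (R)-4-[(E)-oct-3-en-1-yl]-4-(trimethylsilyloxy)cyclopent-2-en-1-one; 19 methyl (R,E)-4-acetoxy-7-oxohept-5-enoate
Product: 21 methyl (4R,5E)-4-acetoxy-7-hydroxy-7-[(5S)-5-[(E)-oct-3-en-1-yl]-2-oxo-5-(trimethylsilyloxy)cyclopent-3-en-1-yl]hept-5-enoate (C7/C8 epimers), via lithium dienolate 20 (not isolated)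
Conditions: LDA (1.0 equiv), THF, −78 °C; then 19, −78 °C; NH4Cl
Reagents that add atoms: none
Why: Kinetic deprotonation at the only enolisable position (C8) gives the cross-conjugated lithium dienolate, whose aldol 1,2-addition to the aldehyde at −78 °C should outpace attack on the acetate or ester, the uncontrolled C7 and C8 centres being erased in step 14.

Step 14
Reactants: 21 aldol adduct (C7/C8 epimers)
Product: 23 methyl (4R,5E,7E)-4-acetoxy-7-[(5S)-5-[(E)-oct-3-en-1-yl]-2-oxo-5-(trimethylsilyloxy)cyclopent-3-en-1-ylidene]hept-5-enoate, via C7 mesylate 22 (not isolated)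
Conditions: MsCl, Et3N, CH2Cl2, −20 °C; then DBU, 0 °C
Reagents that add atoms: none
Why: Mesylation of the C7 hydroxyl and E1cB elimination through the C8 enolate should give the cross-conjugated trienone, expected mainly as the 7E alkylidene that is carried on, with C5=C6 unchanged.

Step 15
Reactants: 23 7E trienone trimethylsilyl ether
Product: 24 methyl (4R,5E,7E)-4-acetoxy-7-[(5S)-5-hydroxy-5-[(E)-oct-3-en-1-yl]-2-oxocyclopent-3-en-1-ylidene]hept-5-enoate
Conditions: HF·pyridine, pyridine/THF, 0 °C
Reagents that add atoms: none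
Why: Buffered fluoride desilylation removes the tertiary trimethylsilyl ether without affecting the acetate, the ester or the dienone.

Step 16
Reactants: 24 7E 12-hydroxy trienone
Product: 25 methyl (4R,5E,7E)-4-acetoxy-7-[(5S)-5-acetoxy-5-[(E)-oct-3-en-1-yl]-2-oxocyclopent-3-en-1-ylidene]hept-5-enoate
Conditions: Ac2O, DMAP, Et3N, CH2Cl2, rt
Reagents that add atoms: acetic anhydride, CC(=O)OC(C)=O
Why: DMAP-catalysed acylation through the N-acetylpyridinium ion esterifies the hindered tertiary alcohol, which resists ionisation because the derived cation would be of cyclopentadienone type.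

Step 17
Reactants: 25 7E seco-trienone diacetate
Product: 27 tricycloclavulone, via (5E,7Z,15E)-seco-trienone diacetate 26 (not isolated)
Conditions: hν (350–366 nm, Pyrex), degassed MeCN (2 mM), 0–20 °C
Reagents that add atoms: none
Why: Light first equilibrates 25 with its 7Z isomer 26 through the twisted triplet of the C9=O/C7=C8/C5=C6 dienone arm, and this triplet, which carries its spin at C8 and C7 and none at C10 or C11, is intercepted by the tethered C15=C16 alkene, so the ring enone is not expected to compete. The closest known reaction type is the intramolecular enone–alkene [2+2] photocycloaddition of 1,6-dienes with a three-atom tether (rule of five, straight adduct). C8 bonds to C15 in a 5-exo (1,5) closure that forms the cyclopentane C8–C12–C13–C14–C15, and the triplet 1,4-diradical left at C7 (allylic) and C16 closes the four-membered ring C7–C8–C15–C16 by radical recombination after intersystem crossing. C8 and C15 are set by the C12 stereocentre, because the tether can reach C8 only from the face on which it leaves C12 (anti to the acetate) and can only close to cis-fused 5/5 and 4/5 rings. C7 and C16 are set in the diradical collapse, where the butyl group should stay anti to C14 (memory of the 15E alkene) and the C5=C6 arm should settle on the C9 side away from C12, which is the cis C6/butyl arrangement of the target. The step needs straight regiochemistry, reaction at C7=C8 only, collapse faster than C15–C16 rotation and retention of 5E, secured in turn by the tether length, by triplet localisation, by the short life of the diradical and, least firmly, by an E-rich photostationary state at C5=C6.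

**Compound list**

1 | oct-3-yn-1-ol | CCCCC#CCCO | starting material
2 | (E)-oct-3-en-1-ol | CCCC/C=C/CCO | intermediate
3 | (E)-1-bromooct-3-ene | CCCC/C=C/CCBr | intermediate
4 | (S)-4-(tert-butyldimethylsilyloxy)cyclopent-2-en-1-one | O=C1C=C[C@@H](O[Si](C)(C)C(C)(C)C)C1 | starting material
5 | (E)-oct-3-enylmagnesium bromide | CCCC/C=C/CC[Mg]Br | intermediate
6 | (1R,4S)-4-(tert-butyldimethylsilyloxy)-1-[(E)-oct-3-en-1-yl]cyclopent-2-en-1-ol | CCCC/C=C/CC[C@]1(O)C=C[C@@H](O[Si](C)(C)C(C)(C)C)C1 | intermediate
7 | (1R,4S)-1-[(E)-oct-3-en-1-yl]cyclopent-2-ene-1,4-diol | CCCC/C=C/CC[C@]1(O)C=C[C@@H](O)C1 | intermediate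
8 | (R)-4-hydroxy-4-[(E)-oct-3-en-1-yl]cyclopent-2-en-1-one | CCCC/C=C/CC[C@]1(O)C=CC(=O)C1 | intermediate
9 | (R)-4-[(E)-oct-3-en-1-yl]-4-(trimethylsilyloxy)cyclopent-2-en-1-one | CCCC/C=C/CC[C@]1(O[Si](C)(C)C)C=CC(=O)C1 | intermediate
10 | D-glutamic acid | N[C@H](CCC(O)=O)C(O)=O | starting material
11 | (R)-5-oxotetrahydrofuran-2-carboxylic acid | OC(=O)[C@H]1CCC(=O)O1 | intermediate
12 | (R)-5-(hydroxymethyl)dihydrofuran-2(3H)-one | OC[C@H]1CCC(=O)O1 | intermediate
13 | (R)-5-oxotetrahydrofuran-2-carbaldehyde | O=C[C@H]1CCC(=O)O1 | intermediate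
14 | (E)-3-[(R)-5-oxotetrahydrofuran-2-yl]prop-2-enal | O=C/C=C/[C@H]1CCC(=O)O1 | intermediate
15 | (R)-5-[(E)-3,3-dimethoxyprop-1-en-1-yl]dihydrofuran-2(3H)-one | COC(OC)/C=C/[C@H]1CCC(=O)O1 | intermediate
16 | potassium (R,E)-4-hydroxy-7,7-dimethoxyhept-5-enoate | COC(OC)/C=C/[C@H](O)CCC(=O)[O-].[K+] | intermediate
17 | methyl (R,E)-4-hydroxy-7,7-dimethoxyhept-5-enoate | COC(OC)/C=C/[C@H](O)CCC(=O)OC | intermediate
18 | methyl (R,E)-4-acetoxy-7,7-dimethoxyhept-5-enoate | COC(OC)/C=C/[C@H](OC(C)=O)CCC(=O)OC | intermediate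
19 | methyl (R,E)-4-acetoxy-7-oxohept-5-enoate | O=C/C=C/[C@H](OC(C)=O)CCC(=O)OC | intermediate
20 | lithium dienolate of 9 (lithium 4-octenyl-4-trimethylsilyloxycyclopenta-1,3-dien-1-olate) | CCCC/C=C/CC[C@]1(O[Si](C)(C)C)C=CC(O[Li])=C1 | intermediate
21 | methyl (4R,5E)-4-acetoxy-7-hydroxy-7-[(5S)-5-[(E)-oct-3-en-1-yl]-2-oxo-5-(trimethylsilyloxy)cyclopent-3-en-1-yl]hept-5-enoate, C7/C8 epimers | CCCC/C=C/CC[C@]1(O[Si](C)(C)C)C=CC(=O)C1C(O)/C=C/[C@@H](CCC(=O)OC)OC(C)=O | intermediate
22 | C7 methanesulfonate of 21 | CCCC/C=C/CC[C@]1(O[Si](C)(C)C)C=CC(=O)C1C(OS(C)(=O)=O)/C=C/[C@@H](CCC(=O)OC)OC(C)=O | intermediate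
23 | methyl (4R,5E,7E)-4-acetoxy-7-[(5S)-5-[(E)-oct-3-en-1-yl]-2-oxo-5-(trimethylsilyloxy)cyclopent-3-en-1-ylidene]hept-5-enoate | CCCC/C=C/CC[C@]1(O[Si](C)(C)C)C=CC(=O)/C1=C/C=C/[C@@H](CCC(=O)OC)OC(C)=O | intermediate
24 | methyl (4R,5E,7E)-4-acetoxy-7-[(5S)-5-hydroxy-5-[(E)-oct-3-en-1-yl]-2-oxocyclopent-3-en-1-ylidene]hept-5-enoate | CCCC/C=C/CC[C@]1(O)C=CC(=O)/C1=C/C=C/[C@@H](CCC(=O)OC)OC(C)=O | intermediate
25 | methyl (4R,5E,7E)-4-acetoxy-7-[(5S)-5-acetoxy-5-[(E)-oct-3-en-1-yl]-2-oxocyclopent-3-en-1-ylidene]hept-5-enoate (7E seco-trienone diacetate) | CCCC/C=C/CC[C@]1(OC(C)=O)C=CC(=O)/C1=C/C=C/[C@@H](CCC(=O)OC)OC(C)=O | intermediate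
26 | methyl (4R,5E,7Z)-4-acetoxy-7-[(5S)-5-acetoxy-5-[(E)-oct-3-en-1-yl]-2-oxocyclopent-3-en-1-ylidene]hept-5-enoate (7Z seco-trienone diacetate) | CCCC/C=C/CC[C@]1(OC(C)=O)C=CC(=O)/C1=C\C=C\[C@@H](CCC(=O)OC)OC(C)=O | intermediate
27 | tricycloclavulone | CCCC[C@H]1[C@@H](/C=C/[C@@H](CCC(=O)OC)OC(C)=O)[C@]23C(=O)C=C[C@@]2(OC(C)=O)CC[C@H]13 | target

**Step count**

Total: 17 steps. Longest linear sequence: 11 steps (steps 1–6 then 13–17, or equally 7–12 then 13–17).

**Steps most likely to fail**

1. Step 17 (photocycloaddition). What may go wrong: radiationless decay of the trienone triplet by twisting about C7=C8 and C5=C6 outruns C8–C15 bonding, the ring enone C10=C11 captures the tethered alkene instead, or the C5=C6 geometry drifts to Z before closure. Fallback, from 25 back to 27: the carbonyl is taken out of the chromophore so that only a 1,3-diene can be excited. Luche reduction of 25 (NaBH4, CeCl3·7H2O, MeOH, −78 °C) should give the C9 carbinol of the trienone F1 (both C9 epimers usable), in which C10=C11 is an isolated alkene. Visible-light triplet sensitisation of its C5=C6–C7=C8 diene ([Ir(dF(CF3)ppy)2(dtbbpy)]PF6, blue LEDs, degassed DMSO) is the known intramolecular diene–alkene [2+2] that gives vinylcyclobutanes. It should form the same C8–C15 and C7–C16 bonds under the same tether control and give the tricyclic C9 carbinol F2. Dess–Martin oxidation of the allylic alcohol of F2 returns 27.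

2. Step 13 (aldol coupling). What may go wrong: proton transfer from the enal or acyl transfer from its acetate to the lithium dienolate, loss of silanolate from the dienolate, or retro-aldol on work-up. Fallback, from 9 back to 23: the C7=C8 bond is made by olefination instead of aldol and dehydration. The lithium dienolate 20 of 9 is C-phosphinylated with diethyl chlorophosphite to the β-keto phosphonite F3, which is oxidised in air in the same flask to the β-keto phosphonate F4. Horner–Wadsworth–Emmons reaction of F4 with enal 19 under LiCl/DBU in MeCN should give trienone 23 directly, so that neither 21 nor 22 is needed.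

3. Step 3 (1,2-addition that sets C12). What may go wrong: poor facial selectivity, enolisation of 4 with loss of silanolate, or conjugate addition, each of which lowers the enantiopurity or the supply of 8. Fallback, from 3 (as its Grignard reagent 5) back to 8: 5 is added at −78 °C in THF to cyclopent-4-ene-1,3-dione (O=C1C=CC(=O)C1), which gives the racemic hydroxy enone F5 in one step without a relay stereocentre. Preparative chromatography on a chiral stationary phase then delivers 8 and the unwanted (S)-hydroxy enone F6, which is discarded. Steps 4 and 5 are bypassed.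

**Further compounds**

F1 | step 17 | methyl (4R,5E)-4-acetoxy-7-[(5S)-5-acetoxy-2-hydroxy-5-[(E)-oct-3-en-1-yl]cyclopent-3-en-1-ylidene]hept-5-enoate (C9 carbinol of 25, C9 epimers) | CCCC/C=C/CC[C@]1(OC(C)=O)C=CC(O)/C1=C/C=C/[C@@H](CCC(=O)OC)OC(C)=O
F2 | step 17 | 9-hydroxy analogue of tricycloclavulone (tricyclic C9 carbinol, C9 epimers) | CCCC[C@H]1[C@@H](/C=C/[C@@H](CCC(=O)OC)OC(C)=O)[C@]23C(O)C=C[C@@]2(OC(C)=O)CC[C@H]13
F3 | step 13 | diethyl [(5S)-5-[(E)-oct-3-en-1-yl]-2-oxo-5-(trimethylsilyloxy)cyclopent-3-en-1-yl]phosphonite | CCCC/C=C/CC[C@]1(O[Si](C)(C)C)C=CC(=O)C1P(OCC)OCC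
F4 | step 13 | diethyl [(5S)-5-[(E)-oct-3-en-1-yl]-2-oxo-5-(trimethylsilyloxy)cyclopent-3-en-1-yl]phosphonate | CCCC/C=C/CC[C@]1(O[Si](C)(C)C)C=CC(=O)C1P(=O)(OCC)OCC
F5 | step 3 | rac-4-hydroxy-4-[(E)-oct-3-en-1-yl]cyclopent-2-en-1-one | CCCC/C=C/CC1(O)C=CC(=O)C1
F6 | step 3 | (S)-4-hydroxy-4-[(E)-oct-3-en-1-yl]cyclopent-2-en-1-one | CCCC/C=C/CC[C@@]1(O)C=CC(=O)C1
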